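**Retrosynthetic overview**

1. The target is a ten-membered germacranolide (locants: ring C1–C10; lactone carbons C11–C13 closed at O6; C14 = methyl on C10; C15 = CH2OAc on C4). The O8 ester is disconnected first: Mitsunobu esterification with inversion, using acid 6 made by anti-hydrostannation of but-2-yn-1-ol.
2. Key disconnection C7–C8. The homoallylic alcohol array O8–C8–C7–C11=C13 inside the α-methylene-γ-butyrolactone (ring O6–C12–C11–C7–C6) is the retron of a carbonyl allylation. The precursor is the open-chain C8 aldehyde carrying a 3-(bromomethyl)butenolide (C11=C7, CH2Br = C13) at C6. One chromium-mediated step closes the ten-membered ring, sets C7 and C8, and unveils the exocyclic methylene.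
3. The butenolide comes from ring-closing metathesis of a C6 2-(bromomethyl)acrylate. The C5/C6 syn-diol comes from Brown alkoxyallylboration of a (Z)-enal. The (Z)-C3=C4 alkene comes from hydroxyl-directed anti-hydroalumination/iodination of a C2 propargylic alcohol.
4. C2 is set by Noyori transfer hydrogenation of an ynone. C8, C9, C10, C14, C1 and C2 come from (R)-mevalonolactone (C10 from the chiral pool).
5. Ring order: five-membered lactone (step 18), then ten-membered carbocycle (step 21).

Key step: step 21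

Remark: open-chain intermediates are described with the target locants above (chain C8–C9–C10(C14)–C1–C2–C3=C4(C15)–C5–C6–C7). Compounds 11 and 20 are taken as catalogue compounds (each is otherwise one O-alkylation from propargyl or allyl alcohol). The sense of induction in steps 9 and 13 is assigned from the established models for these reagents.

**Route**

Step 1
Reactants: 1 but-2-yn-1-ol
Product: 2 (Z)-2-(tributylstannyl)but-2-en-1-ol
Conditions: Bu3SnH, [Cp*RuCl]4 (1.5 mol %), CH2Cl2, rt
Reagents that add atoms: tributyltin hydride, CCCC[SnH](CCCC)CCCC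
Why: Ruthenium-catalysed trans-hydrostannation of a propargylic alcohol, in which the hydroxyl group steers tin to the proximal alkyne carbon and H and Sn add anti, fixing the angelate-type geometry.

Step 2
Reactants: 2 (Z)-2-(tributylstannyl)but-2-en-1-ol
Product: 3 (Z)-2-iodobut-2-en-1-ol
Conditions: I2, CH2Cl2, 0 °C
Reagents that add atoms: iodine, II
Why: Iododestannylation (tin–iodine exchange) should proceed with retention of the alkene geometry.

Step 3
Reactants: 3 (Z)-2-iodobut-2-en-1-ol
Product: 5 (Z)-2-(hydroxymethyl)but-2-enoic acid, via dilithio alkoxide 4 (not isolated)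
Conditions: t-BuLi (3.2 equiv), Et2O, −78 °C; CO2; aq. HCl
Reagents that add atoms: carbon dioxide, O=C=O
Why: Halogen–lithium exchange on the lithium alkoxide gives a configurationally stable vinyllithium, and its carboxylation should occur with retention, placing the carboxyl group cis to the methyl group.

Step 4
Reactants: 5 (Z)-2-(hydroxymethyl)but-2-enoic acid
Product: 6 (Z)-2-(acetoxymethyl)but-2-enoic acid
Conditions: Ac2O, pyridine, CH2Cl2, 0 °C to rt; then H2O
Reagents that add atoms: acetic anhydride, CC(=O)OC(C)=O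
Why: O-Acetylation of the primary allylic alcohol without DMAP (to avoid conjugate-addition isomerisation); the transient mixed anhydride of the acid is hydrolysed on aqueous work-up.

Step 5
Reactants: 7 (R)-mevalonolactone
Product: 8 (3R)-3,5-dihydroxy-N-methoxy-N,3-dimethylpentanamide
Conditions: MeNH(OMe)·HCl, AlMe3, CH2Cl2, 0 °C to rt
Reagents that add atoms: N,O-dimethylhydroxylamine hydrochloride, CNOC.Cl
Why: Weinreb aminolysis of the δ-lactone by the aluminium amide; the C10 stereocentre comes from the chiral pool and is not touched.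

Step 6
Reactants: 8 (3R)-3,5-dihydroxy-N-methoxy-N,3-dimethylpentanamide
Product: 9 (3R)-5-(tert-butyldimethylsilyloxy)-3-hydroxy-N-methoxy-N,3-dimethylpentanamide
Conditions: TBSCl, imidazole, CH2Cl2, 0 °C
Reagents that add atoms: tert-butyldimethylsilyl chloride, CC(C)(C)[Si](C)(C)Cl
Why: Sterically controlled silylation of the primary (C8) over the tertiary hydroxyl.

Step 7
Reactants: 9 (3R)-5-(tert-butyldimethylsilyloxy)-3-hydroxy-N-methoxy-N,3-dimethylpentanamide
Product: 10 (3R)-5-(tert-butyldimethylsilyloxy)-N-methoxy-N,3-dimethyl-3-(triethylsilyloxy)pentanamide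
Conditions: TESOTf, 2,6-lutidine, CH2Cl2, −78 to 0 °C
Reagents that add atoms: triethylsilyl trifluoromethanesulfonate, CC[Si](CC)(CC)OS(=O)(=O)C(F)(F)F
Why: Silyl triflate silylation of the tertiary C10 alcohol, which blocks oxa-Michael closure of the coming ynone and retro-aldol pathways.

Step 8
Reactants: 10 (3R)-5-(tert-butyldimethylsilyloxy)-N-methoxy-N,3-dimethyl-3-(triethylsilyloxy)pentanamide; 11 1-methoxy-4-[(prop-2-yn-1-yloxy)methyl]benzene (PMB propargyl ether)
Product: 13 (6R)-8-(tert-butyldimethylsilyloxy)-1-(4-methoxybenzyloxy)-6-methyl-6-(triethylsilyloxy)oct-2-yn-4-one, via lithium acetylide 12 (not isolated)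
Conditions: 11, n-BuLi, THF, −78 °C; then 10, −78 to −20 °C; aq. NH4Cl
Reagents that add atoms: none
Why: Weinreb ketone synthesis, in which the lithium acetylide adds only once because the chelated tetrahedral intermediate survives until work-up.

Step 9
Reactants: 13 (6R)-8-(tert-butyldimethylsilyloxy)-1-(4-methoxybenzyloxy)-6-methyl-6-(triethylsilyloxy)oct-2-yn-4-one
Product: 14 (4R,6R)-8-(tert-butyldimethylsilyloxy)-1-(4-methoxybenzyloxy)-6-methyl-6-(triethylsilyloxy)oct-2-yn-4-ol
Conditions: RuCl(p-cymene)[(R,R)-TsDPEN] (2 mol %), KOH (2 mol %), i-PrOH, rt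
Reagents that add atoms: none
Why: Noyori asymmetric transfer hydrogenation of an alkynyl ketone, in which the (R,R)-ligand should deliver hydride to the face giving the (R)-carbinol at C2 (the alkyne acting as the π-substituent) under catalyst control that overrides the remote C10 centre.

Step 10
Reactants: 14 (4R,6R)-8-(tert-butyldimethylsilyloxy)-1-(4-methoxybenzyloxy)-6-methyl-6-(triethylsilyloxy)oct-2-yn-4-ol
Product: 16 (2Z,4R,6R)-8-(tert-butyldimethylsilyloxy)-2-iodo-1-(4-methoxybenzyloxy)-6-methyl-6-(triethylsilyloxy)oct-2-en-4-ol, via cyclic vinylalanate 15 (not isolated)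
Conditions: NaAlH2(OCH2CH2OMe)2 (Red-Al), THF, 0 °C; EtOAc; then I2, THF, −78 to 0 °C
Reagents that add atoms: iodine, II
Why: Hydroxyl-directed trans-hydroalumination of the propargylic alcohol places aluminium on C4 and hydrogen on C3 anti to each other, and iodinolysis with retention should give the iodoalkene with iodine cis to C2, which fixes the (Z)-C3=C4 geometry of the target.

Step 11
Reactants: 16 (2Z,4R,6R)-8-(tert-butyldimethylsilyloxy)-2-iodo-1-(4-methoxybenzyloxy)-6-methyl-6-(triethylsilyloxy)oct-2-en-4-ol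
Product: 17 triisopropylsilyl ether of 16 at the C4 carbinol (target C2)
Conditions: TIPSOTf, 2,6-lutidine, CH2Cl2, −78 to 0 °C
Reagents that add atoms: triisopropylsilyl trifluoromethanesulfonate, CC(C)[Si](C(C)C)(C(C)C)OS(=O)(=O)C(F)(F)F
Why: Silyl triflate silylation of the secondary alcohol; the bulky TIPS group is chosen because it resists 1,4 O-to-C silyl migration in the next step and survives the later selective desilylation.

Step 12
Reactants: 17 triisopropylsilyl ether of 16
Product: 19 (2Z,4R,6R)-8-(tert-butyldimethylsilyloxy)-2-[(4-methoxybenzyloxy)methyl]-6-methyl-6-(triethylsilyloxy)-4-(triisopropylsilyloxy)oct-2-enal, via vinyllithium 18 (not isolated)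
Conditions: t-BuLi (2.1 equiv), Et2O, −78 °C; DMF, −78 to 0 °C; aq. NH4Cl
Reagents that add atoms: N,N-dimethylformamide, CN(C)C=O
Why: Iodine–lithium exchange followed by formylation with DMF should occur with retention of alkene geometry, giving the enal whose formyl carbon (C5) is cis to C2.

Step 13
Reactants: 19 (Z)-enal; 20 3-(methoxymethoxy)prop-1-ene (allyl MOM ether)
Product: 22 (2R,3Z,5S,6S,10R) open chain with C5 OH; C6 OMOM; C7 vinyl; C15 OPMB; C2 OTIPS; C10 OTES; C8 OTBS, via alkoxyallylborane 21 (not isolated)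
Conditions: 20, s-BuLi, THF, −78 °C; (+)-Ipc2BOMe; BF3·OEt2; 19, −78 °C; then NaOH, H2O2, 0 °C to rt
Reagents that add atoms: none
Why: Brown alkoxyallylboration, in which the (Z)-γ-alkoxyallylborane reacts through a closed chair transition state to give the syn 5,6-diol monoether, and the isopinocampheyl groups derived from (−)-α-pinene should select the aldehyde face that gives 5S,6S (reagent control).

Step 14
Reactants: 22 C5 alcohol with C15 OPMB
Product: 23 (2R,3Z,5S,6S,10R) open chain with C5 OH and C15 OH; C6 OMOM; C7 vinyl; C2 OTIPS; C10 OTES; C8 OTBS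
Conditions: DDQ, CH2Cl2/pH 7 buffer, 0 °C
Reagents that add atoms: none
Why: Oxidative cleavage of the p-methoxybenzyl ether by DDQ in wet solvent; silyl and MOM ethers are inert.

Step 15
Reactants: 23 C5,C15-diol
Product: 24 (2R,3Z,5S,6S,10R) open chain with C5 OAc and C15 OAc; C6 OMOM; C7 vinyl; C2 OTIPS; C10 OTES; C8 OTBS
Conditions: Ac2O, pyridine, DMAP (cat.), CH2Cl2, 0 °C to rt
Reagents that add atoms: acetic anhydride, CC(=O)OC(C)=O
Why: DMAP-catalysed acetylation of the primary and the secondary allylic alcohol installs both ring acetates of the target in one operation.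

Step 16
Reactants: 24 diacetate with C6 OMOM
Product: 25 (2R,3Z,5S,6S,10R) open chain with C6 OH; C5 OAc; C15 OAc; C7 vinyl; C2 OTIPS; C10 OTES; C8 OTBS
Conditions: Me2BBr, CH2Cl2, −78 °C; then NaHCO3, THF/H2O
Reagents that add atoms: none
Why: Lewis-acid cleavage of the MOM acetal by dimethylboron bromide at low temperature, conditions that leave silyl ethers and acetates in place.

Step 17
Reactants: 25 C6 alcohol; 26 2-(bromomethyl)acrylic acid
Product: 27 C6 2-(bromomethyl)acrylate ester of 25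
Conditions: 26, DIC, DMAP (10 mol %), CH2Cl2, −20 to 0 °C
Reagents that add atoms: none
Why: Steglich (carbodiimide) esterification of the C6 alcohol, run cold and with little DMAP to limit attack of the catalyst on the allylic bromide and acetyl migration from O5.

Step 18
Reactants: 27 C6 2-(bromomethyl)acrylate
Product: 28 (2R,3Z,5S,6S,10R) open chain ending in a 3-(bromomethyl)furan-2(5H)-one attached through its C5 (target C6); C5 OAc; C15 OAc; C2 OTIPS; C10 OTES; C8 OTBS
Conditions: Hoveyda–Grubbs second-generation catalyst RuCl2(H2IMes)(=CH-C6H4-2-O-i-Pr) (10 mol %), toluene, 80 °C, argon sparge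
Reagents that add atoms: none
Why: Ring-closing olefin metathesis between the C7 vinyl group and the 1,1-disubstituted acrylate forms the butenolide (C11=C7) with loss of ethene; the trisubstituted C3=C4 alkene should not take part.

Step 19
Reactants: 28 silyl-protected bromomethyl butenolide
Product: 29 (2R,3Z,5S,6S,10R) C8,C10-diol with C2 OTIPS; C5 OAc; C15 OAc; 3-(bromomethyl)butenolide
Conditions: HF·pyridine, THF, 0 °C to rt
Reagents that add atoms: none
Why: Selective desilylation, in which acidic fluoride should cleave the primary TBS and the tertiary TES ether much faster than the hindered secondary allylic TIPS ether.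

Step 20
Reactants: 29 C8,C10-diol
Product: 30 (2R,3Z,5S,6S,10S) C8 aldehyde with free C10 OH; C2 OTIPS; C5 OAc; C15 OAc; 3-(bromomethyl)butenolide
Conditions: Dess–Martin periodinane, NaHCO3, CH2Cl2, 0 °C to rt
Reagents that add atoms: none
Why: Dess–Martin oxidation of the primary alcohol to the aldehyde; the tertiary alcohol cannot be oxidised and the buffered conditions spare the allylic bromide.

Step 21
Reactants: 30 C8 aldehyde carrying the 3-(bromomethyl)butenolide
Product: 32 (2R,3Z,5S,6S,7R,8S,10R) ten-membered 6,12-olide with C8 OH; C10 OH; C2 OTIPS; C5 OAc; C15 OAc; exocyclic C11=C13, via allylchromium species 31 (not isolated)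
Conditions: CrCl2 (10 equiv), THF, rt, syringe-pump addition of 30 (final 0.003 M); aq. NH4Cl
Reagents that add atoms: none
Why: Divalent chromium reduces the allylic C13–Br bond by two single-electron transfers to a trivalent allylchromium species, which adds to the C8 aldehyde through its γ-carbon C7 (SE2′) in a six-membered Zimmerman–Traxler transition state, so that the butenolide double bond moves to the exocyclic C11=C13 position. The closest known reactions are the chromium-mediated intramolecular Nozaki–Hiyama–Kishi allylations that close ten-membered germacranolide rings and the intermolecular Barbier allylation of aldehydes with 3-(bromomethyl)furan-2(5H)-one. The ten-membered carbocycle is closed by a 10-exo-trig attack on the aldehyde, and the five-membered lactone, already present, becomes trans-fused. C7 is controlled by C6, because the aldehyde should add to the butenolide face anti to the C5 substituent; C8 is controlled by the chair transition state, in which the ring-locked allyl unit holds C6 pseudo-equatorial (an E-type γ-substituent) and the aldehyde chain C9 sits equatorial, which should give the 7,8-anti (8S) alcohol. The step needs chemoselective metalation (CrCl2 reduces only the allylic bromide, not the allylic acetates or the lactone), γ- over α-attack (inherent to allylchromium reagents) and ring closure over oligomerisation, which is served by high dilution and by the (Z)-C3=C4 alkene and quaternary C10 that fold the chain. The 8S configuration is the one required for the inverting esterification of step 22.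

Step 22
Reactants: 32 macrocyclic (8S)-alcohol; 6 (Z)-2-(acetoxymethyl)but-2-enoic acid
Product: 33 (2R,3Z,5S,6S,7R,8R,10R) C2 triisopropylsilyl ether of the target
Conditions: 6, PPh3, DIAD, toluene, 0 °C to rt
Reagents that add atoms: none
Why: Mitsunobu esterification, in which the carboxylate displaces the C8 oxyphosphonium ion with inversion (8S to 8R); the (Z)-acid is not activated at its carbonyl group and should keep its geometry, and the tertiary C10 alcohol is inert.

Step 23
Reactants: 33 C2 triisopropylsilyl ether of the target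
Product: 34 CNP0126757.1 (2R,3Z,5S,6S,7R,8R,10S)
Conditions: HF·pyridine, pyridine, THF, 0 °C to rt
Reagents that add atoms: none
Why: Fluoride-mediated desilylation under acidic, non-basic conditions should free the C2 alcohol while sparing the three acetates, the enoate ester and the α-methylene lactone.

**Compound list**

1 | but-2-yn-1-ol | CC#CCO | starting material
2 | (Z)-2-(tributylstannyl)but-2-en-1-ol | C/C=C(/CO)[Sn](CCCC)(CCCC)CCCC | intermediate
3 | (Z)-2-iodobut-2-en-1-ol | C/C=C(/CO)I | intermediate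
4 | lithium (E)-2-lithiobut-2-en-1-olate (dilithio alkoxide, not isolated) | C/C=C(/CO[Li])[Li] | intermediate
5 | (Z)-2-(hydroxymethyl)but-2-enoic acid | C/C=C(/CO)C(=O)O | intermediate
6 | (Z)-2-(acetoxymethyl)but-2-enoic acid | C/C=C(/COC(C)=O)C(=O)O | intermediate
7 | (R)-mevalonolactone, (4R)-4-hydroxy-4-methyloxan-2-one | C[C@@]1(O)CCOC(=O)C1 | starting material
8 | (3R)-3,5-dihydroxy-N-methoxy-N,3-dimethylpentanamide | OCC[C@@](C)(O)CC(=O)N(C)OC | intermediate
9 | (3R)-5-(tert-butyldimethylsilyloxy)-3-hydroxy-N-methoxy-N,3-dimethylpentanamide | CC(C)(C)[Si](C)(C)OCC[C@@](C)(O)CC(=O)N(C)OC | intermediate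
10 | (3R)-5-(tert-butyldimethylsilyloxy)-N-methoxy-N,3-dimethyl-3-(triethylsilyloxy)pentanamide | CC(C)(C)[Si](C)(C)OCC[C@@](C)(O[Si](CC)(CC)CC)CC(=O)N(C)OC | intermediate
11 | 1-methoxy-4-[(prop-2-yn-1-yloxy)methyl]benzene (PMB propargyl ether) | C#CCOCc1ccc(OC)cc1 | starting material
12 | lithium acetylide of 11 (not isolated) | [Li]C#CCOCc1ccc(OC)cc1 | intermediate
13 | (6R)-8-(tert-butyldimethylsilyloxy)-1-(4-methoxybenzyloxy)-6-methyl-6-(triethylsilyloxy)oct-2-yn-4-one | CC(C)(C)[Si](C)(C)OCC[C@@](C)(O[Si](CC)(CC)CC)CC(=O)C#CCOCc1ccc(OC)cc1 | intermediate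
14 | (4R,6R)-8-(tert-butyldimethylsilyloxy)-1-(4-methoxybenzyloxy)-6-methyl-6-(triethylsilyloxy)oct-2-yn-4-ol | CC(C)(C)[Si](C)(C)OCC[C@@](C)(O[Si](CC)(CC)CC)C[C@@H](O)C#CCOCc1ccc(OC)cc1 | intermediate
15 | sodium cyclic alkoxy(vinyl)alanate from 14 (five-membered O2–Al–C4=C3–C2 ring, not isolated) | CC(C)(C)[Si](C)(C)OCC[C@@](C)(O[Si](CC)(CC)CC)C[C@@H](O[Al-]1(OCCOC)OCCOC)C=C1COCc2ccc(OC)cc2.[Na+] | intermediate
16 | (2Z,4R,6R)-8-(tert-butyldimethylsilyloxy)-2-iodo-1-(4-methoxybenzyloxy)-6-methyl-6-(triethylsilyloxy)oct-2-en-4-ol | CC(C)(C)[Si](C)(C)OCC[C@@](C)(O[Si](CC)(CC)CC)C[C@@H](O)/C=C(/COCc1ccc(OC)cc1)I | intermediate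
17 | triisopropylsilyl ether of 16 (target C2 OTIPS) | CC(C)(C)[Si](C)(C)OCC[C@@](C)(O[Si](CC)(CC)CC)C[C@@H](O[Si](C(C)C)(C(C)C)C(C)C)/C=C(/COCc1ccc(OC)cc1)I | intermediate
18 | vinyllithium from 17 (lithium on C4, not isolated) | CC(C)(C)[Si](C)(C)OCC[C@@](C)(O[Si](CC)(CC)CC)C[C@@H](O[Si](C(C)C)(C(C)C)C(C)C)/C=C(/COCc1ccc(OC)cc1)[Li] | intermediate
19 | (2Z,4R,6R)-8-(tert-butyldimethylsilyloxy)-2-[(4-methoxybenzyloxy)methyl]-6-methyl-6-(triethylsilyloxy)-4-(triisopropylsilyloxy)oct-2-enal | CC(C)(C)[Si](C)(C)OCC[C@@](C)(O[Si](CC)(CC)CC)C[C@@H](O[Si](C(C)C)(C(C)C)C(C)C)/C=C(/COCc1ccc(OC)cc1)C=O | intermediate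
20 | 3-(methoxymethoxy)prop-1-ene (allyl MOM ether) | C=CCOCOC | starting material
21 | [(Z)-3-(methoxymethoxy)allyl]diisopinocampheylborane from (+)-Ipc2BOMe (not isolated) | COCO/C=C\CB([C@H]1C[C@H]2C[C@@H]([C@@H]1C)C2(C)C)[C@H]1C[C@H]2C[C@@H]([C@@H]1C)C2(C)C | intermediate
22 | (2R,3Z,5S,6S,10R) open chain: C5 OH, C6 OMOM, C7 vinyl, C15 OPMB, C2 OTIPS, C10 OTES, C8 OTBS | CC(C)(C)[Si](C)(C)OCC[C@@](C)(O[Si](CC)(CC)CC)C[C@@H](O[Si](C(C)C)(C(C)C)C(C)C)/C=C(/COCc1ccc(OC)cc1)[C@H](O)[C@@H](OCOC)C=C | intermediate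
23 | (2R,3Z,5S,6S,10R) open chain: C5 OH, C15 OH, C6 OMOM, C7 vinyl, C2 OTIPS, C10 OTES, C8 OTBS | CC(C)(C)[Si](C)(C)OCC[C@@](C)(O[Si](CC)(CC)CC)C[C@@H](O[Si](C(C)C)(C(C)C)C(C)C)/C=C(/CO)[C@H](O)[C@@H](OCOC)C=C | intermediate
24 | (2R,3Z,5S,6S,10R) open chain: C5 OAc, C15 OAc, C6 OMOM, C7 vinyl, C2 OTIPS, C10 OTES, C8 OTBS | CC(C)(C)[Si](C)(C)OCC[C@@](C)(O[Si](CC)(CC)CC)C[C@@H](O[Si](C(C)C)(C(C)C)C(C)C)/C=C(/COC(C)=O)[C@H](OC(C)=O)[C@@H](OCOC)C=C | intermediate
25 | (2R,3Z,5S,6S,10R) open chain: C6 OH, C5 OAc, C15 OAc, C7 vinyl, C2 OTIPS, C10 OTES, C8 OTBS | CC(C)(C)[Si](C)(C)OCC[C@@](C)(O[Si](CC)(CC)CC)C[C@@H](O[Si](C(C)C)(C(C)C)C(C)C)/C=C(/COC(C)=O)[C@H](OC(C)=O)[C@@H](O)C=C | intermediate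
26 | 2-(bromomethyl)acrylic acid | C=C(CBr)C(=O)O | starting material
27 | C6 2-(bromomethyl)acrylate of 25 | CC(C)(C)[Si](C)(C)OCC[C@@](C)(O[Si](CC)(CC)CC)C[C@@H](O[Si](C(C)C)(C(C)C)C(C)C)/C=C(/COC(C)=O)[C@H](OC(C)=O)[C@@H](OC(=O)C(=C)CBr)C=C | intermediate
28 | (2R,3Z,5S,6S,10R) open chain ending in a 3-(bromomethyl)furan-2(5H)-one at C6: C5 OAc, C15 OAc, C2 OTIPS, C10 OTES, C8 OTBS | CC(C)(C)[Si](C)(C)OCC[C@@](C)(O[Si](CC)(CC)CC)C[C@@H](O[Si](C(C)C)(C(C)C)C(C)C)/C=C(/COC(C)=O)[C@H](OC(C)=O)[C@H]1OC(=O)C(CBr)=C1 | intermediate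
29 | (2R,3Z,5S,6S,10R) C8,C10-diol: C2 OTIPS, C5 OAc, C15 OAc, 3-(bromomethyl)butenolide | OCC[C@@](C)(O)C[C@@H](O[Si](C(C)C)(C(C)C)C(C)C)/C=C(/COC(C)=O)[C@H](OC(C)=O)[C@H]1OC(=O)C(CBr)=C1 | intermediate
30 | (2R,3Z,5S,6S,10S) C8 aldehyde: C10 OH, C2 OTIPS, C5 OAc, C15 OAc, 3-(bromomethyl)butenolide | O=CC[C@@](C)(O)C[C@@H](O[Si](C(C)C)(C(C)C)C(C)C)/C=C(/COC(C)=O)[C@H](OC(C)=O)[C@H]1OC(=O)C(CBr)=C1 | intermediate
31 | allylchromium dichloride from 30 (trivalent chromium on C13, not isolated) | O=CC[C@@](C)(O)C[C@@H](O[Si](C(C)C)(C(C)C)C(C)C)/C=C(/COC(C)=O)[C@H](OC(C)=O)[C@H]1OC(=O)C(C[Cr](Cl)Cl)=C1 | intermediate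
32 | (2R,3Z,5S,6S,7R,8S,10R) ten-membered 6,12-olide: C8 OH, C10 OH, C2 OTIPS, C5 OAc, C15 OAc, exocyclic C11=C13 | C=C1C(=O)O[C@H]2[C@H]1[C@@H](O)C[C@@](C)(O)C[C@@H](O[Si](C(C)C)(C(C)C)C(C)C)/C=C(/COC(C)=O)[C@@H]2OC(C)=O | intermediate
33 | (2R,3Z,5S,6S,7R,8R,10R) C2 triisopropylsilyl ether of the target | C=C1C(=O)O[C@H]2[C@H]1[C@H](OC(=O)/C(=C\C)COC(C)=O)C[C@@](C)(O)C[C@@H](O[Si](C(C)C)(C(C)C)C(C)C)/C=C(/COC(C)=O)[C@@H]2OC(C)=O | intermediate
34 | CNP0126757.1, (2R,3Z,5S,6S,7R,8R,10S) | C=C1C(=O)O[C@H]2[C@H]1[C@H](OC(=O)/C(=C\C)COC(C)=O)C[C@@](C)(O)C[C@@H](O)/C=C(/COC(C)=O)[C@@H]2OC(C)=O | target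

**Step count and risk**

Total step count: 23 (side-chain acid, steps 1–4; main line, steps 5–23).
Longest linear sequence: 19 steps (steps 5–23, from (R)-mevalonolactone).

Steps most likely to fail:

1. Step 21 (macrocyclic allylation). Intermolecular allylation (oligomerisation) or simple reduction of the allylchromium species may outrun ring closure, and closure may occur on the wrong face at C7. Fallback, from 25 back to 32: esterification of 25 with 2-[(trimethylsilyl)methyl]acrylic acid (DIC, DMAP) gives the C6 2-[(trimethylsilyl)methyl]acrylate F1. Ring-closing metathesis as in step 18 gives the 3-[(trimethylsilyl)methyl]butenolide F2. HF·pyridine gives the C8,C10-diol F3 (the electron-poor allylsilane should resist protodesilylation). Dess–Martin oxidation gives the C8 aldehyde F4. BF3·OEt2 in CH2Cl2 at −78 °C under high dilution then closes the ring by an intramolecular Hosomi–Sakurai allylation through an open transition state to give 32.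

2. Step 22 (Mitsunobu inversion at C8). Elimination of the activated alcohol toward C7 or C9, or sluggish activation of the hindered ring carbinol, may compete with clean inversion. Fallback, from 32 back to 33: chloromethanesulfonyl chloride and pyridine (CH2Cl2, 0 °C) convert 32 into the (8S)-chloromethanesulfonate F5. The caesium salt of 6 (Cs2CO3, 18-crown-6, toluene, 40 °C) then displaces it with inversion to give 33.

3. Step 18 (metathesis in the presence of the allylic bromide). Alkylation of the catalyst by the allylic bromide, or slow turnover on the electron-poor 1,1-disubstituted acrylate, may stop ring closure. Fallback, from 25 back to 28: esterification with 2-{[(4-methoxybenzyl)oxy]methyl}acrylic acid (DIC, DMAP) gives the C6 acrylate F6. Ring-closing metathesis gives the 3-[(4-methoxybenzyloxy)methyl]butenolide F7. DDQ gives the 3-(hydroxymethyl)butenolide F8. Appel bromination (CBr4, PPh3, CH2Cl2, 0 °C) gives 28.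

Further compounds
F1 | step 21 | C6 2-[(trimethylsilyl)methyl]acrylate of 25 | CC(C)(C)[Si](C)(C)OCC[C@@](C)(O[Si](CC)(CC)CC)C[C@@H](O[Si](C(C)C)(C(C)C)C(C)C)/C=C(/COC(C)=O)[C@H](OC(C)=O)[C@@H](OC(=O)C(=C)C[Si](C)(C)C)C=C
F2 | step 21 | 3-[(trimethylsilyl)methyl]butenolide analogue of 28 | CC(C)(C)[Si](C)(C)OCC[C@@](C)(O[Si](CC)(CC)CC)C[C@@H](O[Si](C(C)C)(C(C)C)C(C)C)/C=C(/COC(C)=O)[C@H](OC(C)=O)[C@H]1OC(=O)C(C[Si](C)(C)C)=C1
F3 | step 21 | C8,C10-diol analogue of 29 with CH2SiMe3 in place of CH2Br | OCC[C@@](C)(O)C[C@@H](O[Si](C(C)C)(C(C)C)C(C)C)/C=C(/COC(C)=O)[C@H](OC(C)=O)[C@H]1OC(=O)C(C[Si](C)(C)C)=C1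
F4 | step 21 | C8 aldehyde analogue of 30 with CH2SiMe3 in place of CH2Br | O=CC[C@@](C)(O)C[C@@H](O[Si](C(C)C)(C(C)C)C(C)C)/C=C(/COC(C)=O)[C@H](OC(C)=O)[C@H]1OC(=O)C(C[Si](C)(C)C)=C1
F5 | step 22 | (8S)-chloromethanesulfonate of 32 | C=C1C(=O)O[C@H]2[C@H]1[C@@H](OS(=O)(=O)CCl)C[C@@](C)(O)C[C@@H](O[Si](C(C)C)(C(C)C)C(C)C)/C=C(/COC(C)=O)[C@@H]2OC(C)=O
F6 | step 18 | C6 2-{[(4-methoxybenzyl)oxy]methyl}acrylate of 25 | CC(C)(C)[Si](C)(C)OCC[C@@](C)(O[Si](CC)(CC)CC)C[C@@H](O[Si](C(C)C)(C(C)C)C(C)C)/C=C(/COC(C)=O)[C@H](OC(C)=O)[C@@H](OC(=O)C(=C)COCc1ccc(OC)cc1)C=C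
F7 | step 18 | 3-[(4-methoxybenzyloxy)methyl]butenolide analogue of 28 | CC(C)(C)[Si](C)(C)OCC[C@@](C)(O[Si](CC)(CC)CC)C[C@@H](O[Si](C(C)C)(C(C)C)C(C)C)/C=C(/COC(C)=O)[C@H](OC(C)=O)[C@H]1OC(=O)C(COCc2ccc(OC)cc2)=C1
F8 | step 18 | 3-(hydroxymethyl)butenolide analogue of 28 | CC(C)(C)[Si](C)(C)OCC[C@@](C)(O[Si](CC)(CC)CC)C[C@@H](O[Si](C(C)C)(C(C)C)C(C)C)/C=C(/COC(C)=O)[C@H](OC(C)=O)[C@H]1OC(=O)C(CO)=C1
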